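**Retrosynthetic overview**
- Target ⇒ tetracontanoic acid + tyrosol by ester C–O disconnection; the phenol is masked as a benzyl ether so that only the primary alcohol is acylated.
- Tetracontanoic acid ⇒ methyl 13-oxotetracontanoate ⇒ octacosanoyl chloride + a C12 malonate triester. The fragment-joining C–C bond (C12–C13) is made by a crossed Claisen-type C-acylation, and the ketone is then removed by Wolff–Kishner reduction.
- Octacosanoic acid ⇒ the same disconnection once more: palmitoyl chloride + the same triester (C16 + C12 + C12 = C40).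
- Triester ⇒ dibenzyl malonate + methyl 11-bromoundecanoate (malonate alkylation).
- No ring is formed; the only ring (the benzene ring of tyrosol) is bought.

Assumption: the acyl chain of the SMILES is read as 40 carbons (tetracontanoyl); the target has no stereocentre, so it is a single achiral compound and no stereocontrol is needed.
Convention: sodium or potassium salts formed by simple deprotonation (malonate enolates, phenoxide, carboxylates) count as forms of the numbered compound; the two acid chlorides are used crude after evaporation.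

**Route**

Step 1
Reactants: 1 dibenzyl malonate; 2 methyl 11-bromoundecanoate
Product: 3 1,1-dibenzyl 11-methyl undecane-1,1,11-tricarboxylate
Conditions: NaH (1.2 eq), 1 (1.5 eq), cat. NaI, THF/DMF 4:1, 0 °C → 65 °C
Reagents that add atoms: none
Why: Malonic ester alkylation (SN2) of a primary bromide by the soft sodium malonate, with excess malonate suppressing dialkylation and the methyl ester left untouched; no stereocentre is formed.

Step 2
Reactants: 3 1,1-dibenzyl 11-methyl undecane-1,1,11-tricarboxylate; 4 hexadecanoyl chloride (palmitoyl chloride)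
Product: 5 dibenzyl 2-hexadecanoyl-2-(11-methoxy-11-oxoundecyl)malonate
Conditions: NaH (1.05 eq), toluene/THF, rt; then 4, 0 °C → 50 °C
Reagents that add atoms: none
Why: Crossed Claisen-type condensation (C-acylation of a malonate ester enolate by an acyl chloride, Bowman ketone synthesis), in which the doubly stabilised enolate reacts at carbon and the quaternary, non-enolisable product cannot be deprotonated or acylated again; no stereocentre is formed.

Step 3
Reactants: 5 dibenzyl 2-hexadecanoyl-2-(11-methoxy-11-oxoundecyl)malonate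
Product: 8 methyl 13-oxooctacosanoate, via 2-hexadecanoyl-2-(11-methoxy-11-oxoundecyl)malonic acid 6 (not isolated), via 2-(11-methoxy-11-oxoundecyl)-3-oxooctadecanoic acid 7 (not isolated)
Conditions: H2 (1 atm), 10% Pd/C, EtOAc/THF, rt; filter; toluene, reflux
Reagents that add atoms: none
Why: Hydrogenolysis of both benzyl esters gives an acylmalonic acid that loses two CO2 on warming (β-keto acid decarboxylation), while the methyl ester and the aliphatic ketone survive neutral H2/Pd.

Step 4
Reactants: 8 methyl 13-oxooctacosanoate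
Product: 11 octacosanoic acid, via 13-oxooctacosanoic acid 9 (not isolated), via 13-hydrazinylideneoctacosanoic acid 10 (not isolated)
Conditions: KOH, diethylene glycol, 120 °C; then N2H4·H2O, 130 → 200 °C (water distilled off); then aq HCl
Reagents that add atoms: potassium hydroxide, [K+].[OH-]
Why: Wolff–Kishner reduction (Huang-Minlon procedure) in which the ester is saponified first and the ketone hydrazone then loses N2 under hot KOH to give CH2, conditions a saturated carboxylate tolerates.

Step 5
Reactants: 11 octacosanoic acid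
Product: 12 octacosanoyl chloride
Conditions: SOCl2 (3 eq), cat. DMF, toluene, 70 °C; evaporate
Reagents that add atoms: thionyl chloride, O=S(Cl)Cl
Why: Acid chloride formation through the chlorosulfite (Vilsmeier catalysis by DMF) is quantitative for saturated fatty acids and gives only gaseous by-products.

Step 6
Reactants: 3 1,1-dibenzyl 11-methyl undecane-1,1,11-tricarboxylate; 12 octacosanoyl chloride
Product: 13 dibenzyl 2-(11-methoxy-11-oxoundecyl)-2-octacosanoylmalonate
Conditions: NaH (1.05 eq), toluene/THF, rt; then 12, 45–50 °C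
Reagents that add atoms: none
Why: The same crossed Claisen-type C-acylation of the malonate enolate as in step 2, run warm to keep the C28 acid chloride dissolved, joins the C28 and C12 fragments; no stereocentre is formed.

Step 7
Reactants: 13 dibenzyl 2-(11-methoxy-11-oxoundecyl)-2-octacosanoylmalonate
Product: 16 methyl 13-oxotetracontanoate, via 2-(11-methoxy-11-oxoundecyl)-2-octacosanoylmalonic acid 14 (not isolated), via 2-(11-methoxy-11-oxoundecyl)-3-oxotriacontanoic acid 15 (not isolated)
Conditions: H2 (1 atm), 10% Pd/C, THF/EtOAc, 40 °C; filter hot; toluene, reflux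
Reagents that add atoms: none
Why: Benzyl ester hydrogenolysis followed by double decarboxylation of the acylmalonic acid, exactly as in step 3, leaves the linear C40 keto ester.

Step 8
Reactants: 16 methyl 13-oxotetracontanoate
Product: 19 tetracontanoic acid, via 13-oxotetracontanoic acid 17 (not isolated), via 13-hydrazinylidenetetracontanoic acid 18 (not isolated)
Conditions: KOH, diethylene glycol, 130 °C; then N2H4·H2O, 130 → 200 °C (water distilled off); then aq HCl; recrystallise from hot toluene
Reagents that add atoms: potassium hydroxide, [K+].[OH-]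
Why: Wolff–Kishner reduction (Huang-Minlon procedure) as in step 4, the standard deoxygenation of long-chain keto acids, with the melt at 200 °C keeping the C40 soap in solution.

Step 9
Reactants: 20 tyrosol (4-(2-hydroxyethyl)phenol)
Product: 21 2-[4-(benzyloxy)phenyl]ethanol
Conditions: BnBr (1.05 eq), K2CO3 (1.5 eq), acetone, reflux
Reagents that add atoms: benzyl bromide, BrCc1ccccc1
Why: Williamson ether synthesis that is chemoselective because K2CO3 deprotonates only the phenol (pKa about 10) and not the aliphatic alcohol.

Step 10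
Reactants: 19 tetracontanoic acid
Product: 22 tetracontanoyl chloride
Conditions: SOCl2 (3 eq), cat. DMF, toluene, 80 °C; evaporate
Reagents that add atoms: thionyl chloride, O=S(Cl)Cl
Why: Acid chloride formation as in step 5, with hot toluene dissolving the C40 acid.

Step 11
Reactants: 22 tetracontanoyl chloride; 21 2-[4-(benzyloxy)phenyl]ethanol
Product: 23 2-[4-(benzyloxy)phenyl]ethyl tetracontanoate
Conditions: pyridine (2 eq), cat. DMAP, toluene, 60 °C
Reagents that add atoms: none
Why: DMAP-catalysed acylation (nucleophilic acyl substitution through the acylpyridinium) of an unhindered primary alcohol, with the phenol blocked so that only one ester can form.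

Step 12
Reactants: 23 2-[4-(benzyloxy)phenyl]ethyl tetracontanoate
Product: 24 2-(4-hydroxyphenyl)ethyl tetracontanoate (target)
Conditions: H2 (1 atm), 10% Pd/C, THF/EtOAc, 40 °C
Reagents that add atoms: none
Why: Hydrogenolysis of the aryl benzyl ether frees the phenol under neutral conditions, and the homobenzylic alkyl ester and the saturated chain are inert to H2/Pd.

**Compound list**

1 | dibenzyl malonate | O=C(CC(=O)OCc1ccccc1)OCc1ccccc1 | starting material
2 | methyl 11-bromoundecanoate | COC(=O)CCCCCCCCCCBr | starting material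
3 | 1,1-dibenzyl 11-methyl undecane-1,1,11-tricarboxylate | COC(=O)CCCCCCCCCCC(C(=O)OCc1ccccc1)C(=O)OCc1ccccc1 | intermediate
4 | hexadecanoyl chloride | CCCCCCCCCCCCCCCC(=O)Cl | starting material
5 | dibenzyl 2-hexadecanoyl-2-(11-methoxy-11-oxoundecyl)malonate | CCCCCCCCCCCCCCCC(=O)C(CCCCCCCCCCC(=O)OC)(C(=O)OCc1ccccc1)C(=O)OCc1ccccc1 | intermediate
6 | 2-hexadecanoyl-2-(11-methoxy-11-oxoundecyl)malonic acid | CCCCCCCCCCCCCCCC(=O)C(CCCCCCCCCCC(=O)OC)(C(O)=O)C(O)=O | intermediate
7 | 2-(11-methoxy-11-oxoundecyl)-3-oxooctadecanoic acid | CCCCCCCCCCCCCCCC(=O)C(CCCCCCCCCCC(=O)OC)C(O)=O | intermediate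
8 | methyl 13-oxooctacosanoate | CCCCCCCCCCCCCCCC(=O)CCCCCCCCCCCC(=O)OC | intermediate
9 | 13-oxooctacosanoic acid | CCCCCCCCCCCCCCCC(=O)CCCCCCCCCCCC(O)=O | intermediate
10 | 13-hydrazinylideneoctacosanoic acid | CCCCCCCCCCCCCCCC(=NN)CCCCCCCCCCCC(O)=O | intermediate
11 | octacosanoic acid | CCCCCCCCCCCCCCCCCCCCCCCCCCCC(O)=O | intermediate
12 | octacosanoyl chloride | CCCCCCCCCCCCCCCCCCCCCCCCCCCC(=O)Cl | intermediate
13 | dibenzyl 2-(11-methoxy-11-oxoundecyl)-2-octacosanoylmalonate | CCCCCCCCCCCCCCCCCCCCCCCCCCCC(=O)C(CCCCCCCCCCC(=O)OC)(C(=O)OCc1ccccc1)C(=O)OCc1ccccc1 | intermediate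
14 | 2-(11-methoxy-11-oxoundecyl)-2-octacosanoylmalonic acid | CCCCCCCCCCCCCCCCCCCCCCCCCCCC(=O)C(CCCCCCCCCCC(=O)OC)(C(O)=O)C(O)=O | intermediate
15 | 2-(11-methoxy-11-oxoundecyl)-3-oxotriacontanoic acid | CCCCCCCCCCCCCCCCCCCCCCCCCCCC(=O)C(CCCCCCCCCCC(=O)OC)C(O)=O | intermediate
16 | methyl 13-oxotetracontanoate | CCCCCCCCCCCCCCCCCCCCCCCCCCCC(=O)CCCCCCCCCCCC(=O)OC | intermediate
17 | 13-oxotetracontanoic acid | CCCCCCCCCCCCCCCCCCCCCCCCCCCC(=O)CCCCCCCCCCCC(O)=O | intermediate
18 | 13-hydrazinylidenetetracontanoic acid | CCCCCCCCCCCCCCCCCCCCCCCCCCCC(=NN)CCCCCCCCCCCC(O)=O | intermediate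
19 | tetracontanoic acid | CCCCCCCCCCCCCCCCCCCCCCCCCCCCCCCCCCCCCCCC(O)=O | intermediate
20 | tyrosol (4-(2-hydroxyethyl)phenol) | OCCc1ccc(O)cc1 | starting material
21 | 2-[4-(benzyloxy)phenyl]ethanol | OCCc1ccc(OCc2ccccc2)cc1 | intermediate
22 | tetracontanoyl chloride | CCCCCCCCCCCCCCCCCCCCCCCCCCCCCCCCCCCCCCCC(=O)Cl | intermediate
23 | 2-[4-(benzyloxy)phenyl]ethyl tetracontanoate | CCCCCCCCCCCCCCCCCCCCCCCCCCCCCCCCCCCCCCCC(=O)OCCc1ccc(OCc2ccccc2)cc1 | intermediate
24 | 2-(4-hydroxyphenyl)ethyl tetracontanoate | CCCCCCCCCCCCCCCCCCCCCCCCCCCCCCCCCCCCCCCC(=O)OCCc1ccc(O)cc1 | target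

**Step count**
Total: 12 steps. Longest linear sequence: 11 steps (steps 1–8, then 10–12); step 9 is a one-step side branch.

**Steps most likely to fail, with fallbacks**

Step 6 (C-acylation with the waxy C28 acid chloride: poor solubility, and O-acylation or incomplete reaction at the hindered malonate carbon). The fallback sets out from 12 and comes back at 17. Bought cyclododecanone and morpholine are condensed (cat. TsOH, toluene, Dean–Stark) to 4-(cyclododec-1-en-1-yl)morpholine F1. F1 is acylated with 12 (Et3N, CHCl3, 40 °C) to the enaminone 1-[2-(morpholin-4-yl)cyclododec-1-en-1-yl]octacosan-1-one F2, which aqueous HCl hydrolyses to 2-octacosanoylcyclododecan-1-one F3. KOH in aqueous ethanol/diethylene glycol at 100 °C then opens the ring by retro-Claisen cleavage to 13-oxotetracontanoic acid 17, which goes on through the hydrazine stage of step 8. The C12 donor thus changes from a malonate enolate to a cyclic enamine, and hydrogenolysis/decarboxylation is replaced by ring opening.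

Step 8 (Wolff–Kishner on the C40 keto ester: sparingly soluble soap, and azine formation or incomplete reduction). The fallback sets out from 16 and comes back at 19. The ketone is converted with 1,2-ethanedithiol and BF3·OEt2 in CHCl3 into methyl 12-(2-heptacosyl-1,3-dithiolan-2-yl)dodecanoate F4. Raney nickel in refluxing dioxane/EtOH desulfurises F4 to methyl tetracontanoate F5 (Mozingo reduction). Saponification (KOH, EtOH/toluene, reflux; then aq HCl) gives tetracontanoic acid 19.

Step 11 (acylation with the poorly soluble C40 acid chloride: slow, with hydrolysis back to 19). The fallback sets out from 19, uses unprotected tyrosol 20, and comes back at the target 24. Immobilised Candida antarctica lipase B (Novozym 435) in toluene/2-methyl-2-butanol at 70 °C over 4 Å molecular sieves esterifies only the primary aliphatic hydroxyl of 20 with 19 and leaves the phenol free. This gives 24 directly and makes steps 9–12 unnecessary; it makes no new compound (F0).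

**Further compounds**

F1 | step 6 | 4-(cyclododec-1-en-1-yl)morpholine | C1=C(N2CCOCC2)CCCCCCCCCC1
F2 | step 6 | 1-[2-(morpholin-4-yl)cyclododec-1-en-1-yl]octacosan-1-one | CCCCCCCCCCCCCCCCCCCCCCCCCCCC(=O)C1=C(N2CCOCC2)CCCCCCCCCC1
F3 | step 6 | 2-octacosanoylcyclododecan-1-one | CCCCCCCCCCCCCCCCCCCCCCCCCCCC(=O)C1CCCCCCCCCCC1=O
F4 | step 8 | methyl 12-(2-heptacosyl-1,3-dithiolan-2-yl)dodecanoate | CCCCCCCCCCCCCCCCCCCCCCCCCCCC1(CCCCCCCCCCCC(=O)OC)SCCS1
F5 | step 8 | methyl tetracontanoate | CCCCCCCCCCCCCCCCCCCCCCCCCCCCCCCCCCCCCCCC(=O)OC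
F0 | step 11 | none | none
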